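Everything rests on reading ring B (the dihydrofuran ring) as the furan ring of aromatic 7-methoxybenzofuran whose C2=C3 enol-ether π bond has been saturated: the C3 methyl and the C2 trimethoxyphenyl group (ring C), trans in the target, enter from opposite faces in one operation. The precursor is a four-coordinate lithium borate whose boron carries the benzofuran-2-yl group, ring C and a chiral butane-2,3-diolate. Methylation at C3 drives the aryl group from boron to C2 on the other face, creating both stereocentres and leaving boron as a placeholder for the C2 hydrogen. Protodeboronation and C5 propenylation of ring A (the benzo ring) complete the synthesis.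

Key step: step 2

The enantiomer of the diolate on boron is chosen to direct C3-methylation to the face that leads to the (2R,3R) series.

Step 1
Reactants: 1 (3,4,5-trimethoxyphenyl)boronic acid; 2 threo-butane-2,3-diol, using the enantiomer that gives the (2R,3R)-dihydrobenzofuran in step 2
Product: 3 trans-4,5-dimethyl-2-(3,4,5-trimethoxyphenyl)-1,3,2-dioxaborolane
Conditions: MgSO4, CH2Cl2, rt
Reagents that add atoms: none
Why: Boronic ester formation by condensation of a boronic acid with a 1,2-diol is driven to completion by the drying agent; the two diol stereocentres are spectators and keep their configuration.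

Step 2
Reactants: 4 7-methoxy-1-benzofuran; 3 trans-4,5-dimethyl-2-(3,4,5-trimethoxyphenyl)-1,3,2-dioxaborolane; 5 methyl trifluoromethanesulfonate
Product: 8 (2R,3R)-2-(trans-4,5-dimethyl-1,3,2-dioxaborolan-2-yl)-7-methoxy-3-methyl-2-(3,4,5-trimethoxyphenyl)-2,3-dihydro-1-benzofuran, via (7-methoxy-1-benzofuran-2-yl)lithium 6 (not isolated), via lithium benzofuranyl aryl borate 7 (not isolated)
Conditions: n-BuLi, THF, −78 °C; then 3, −78 °C → rt; THF exchanged for CH2Cl2; MeOTf, −78 → 0 °C
Reagents that add atoms: methyl trifluoromethanesulfonate (compound 5), COS(=O)(=O)C(F)(F)F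
Why: Proposed new method: C2-lithiation of 4 and addition to the trigonal boron of 3 give borate 7, in which C3 is the β-carbon of an enol ether made strongly nucleophilic by the anionic boron at C2; MeOTf should alkylate this carbon, and the oxocarbenium character that develops at C2 is quenched by a 1,2-shift of the trimethoxyphenyl group from boron, antiperiplanar to the incoming methyl, so that C3–CH3 and C2–C1' form on opposite faces while ring B loses its aromaticity. The closest known reaction type is the electrophile-induced dearomative 1,2-metallate rearrangement of indol-2-yl and furan-2-yl boronate complexes; C-methylation of a benzofuran-2-yl complex and asymmetric induction from a diol on boron (instead of a chiral electrophile) are the untested elements. No ring is closed. C2 is controlled by the stereospecific anti geometry of the shift relative to C3 (aryl trans to methyl, boron cis to methyl), and the absolute configuration at C3 by the diolate, whose methyl groups make the two rotamers with the migrating aryl above or below the benzofuran plane diastereomeric. Because the diol stays in the product, the two possible anti adducts are diastereomers, so a modest facial preference can be raised by chromatography or crystallisation of 8 before the auxiliary is removed. The step further needs C3-methylation to outrun O-methylation of the diolate and attack on ring C, which the high nucleophilicity of the boron-substituted enol-ether carbon, the low temperature and the exchange of THF (which MeOTf would ring-open) for CH2Cl2 should secure.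

Step 3
Reactants: 8 (2R,3R)-2-(trans-4,5-dimethyl-1,3,2-dioxaborolan-2-yl)-7-methoxy-3-methyl-2-(3,4,5-trimethoxyphenyl)-2,3-dihydro-1-benzofuran
Product: 9 (2R,3R)-7-methoxy-3-methyl-2-(3,4,5-trimethoxyphenyl)-2,3-dihydro-1-benzofuran
Conditions: CsF, H2O (1.1 equiv), 1,4-dioxane, 45 °C
Reagents that add atoms: none
Why: Fluoride-promoted protodeboronation of a tertiary benzylic boronic ester is known to replace boron by hydrogen with retention, the proton coming from water held at the fluoroborate on the face that boron leaves (fluoride only activates boron and returns as CsF on work-up); the C2 hydrogen therefore ends up cis to the C3 methyl, the aryl group stays trans to it, and C3 is not touched.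

Step 4
Reactants: 9 (2R,3R)-7-methoxy-3-methyl-2-(3,4,5-trimethoxyphenyl)-2,3-dihydro-1-benzofuran; 10 (E)-1-bromoprop-1-ene
Product: 12 (2R,3R)-7-methoxy-3-methyl-5-[(1E)-prop-1-en-1-yl]-2-(3,4,5-trimethoxyphenyl)-2,3-dihydro-1-benzofuran, via aryl pinacol boronate 11 (not isolated)
Conditions: [Ir(cod)(OMe)]2 (cat.), dtbpy, B2pin2, THF, 80 °C; volatiles removed; then Pd(dppf)Cl2 (cat.), K3PO4, 10, THF/H2O, 60 °C, sealed tube
Reagents that add atoms: none
Why: One-pot iridium-catalysed C–H borylation and Suzuki–Miyaura coupling: the borylation is sterically controlled and should take C5–H of ring A, the only aryl C–H without an ortho substituent (C4–H and C6–H each have one, the two C–H bonds of ring C have two), and the coupling of the aryl boronate with the alkenyl bromide at zerovalent palladium retains the E geometry; the boron brought in by B2pin2 is carried only in 11 and leaves again, and neither stereocentre is involved.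

Compound list
1 | (3,4,5-trimethoxyphenyl)boronic acid | COc1cc(B(O)O)cc(OC)c1OC | starting material
2 | threo-butane-2,3-diol (one enantiomer; hand of the diol not drawn here or in 3, 7 and 8) | CC(O)C(C)O | starting material
3 | trans-4,5-dimethyl-2-(3,4,5-trimethoxyphenyl)-1,3,2-dioxaborolane | COc1cc(B2OC(C)C(C)O2)cc(OC)c1OC | intermediate
4 | 7-methoxy-1-benzofuran | COc1cccc2ccoc12 | starting material
5 | methyl trifluoromethanesulfonate | COS(=O)(=O)C(F)(F)F | starting material
6 | (7-methoxy-1-benzofuran-2-yl)lithium | [Li]c1cc2cccc(OC)c2o1 | intermediate (not isolated)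
7 | lithium (threo-butane-2,3-diolato)(7-methoxy-1-benzofuran-2-yl)(3,4,5-trimethoxyphenyl)borate | [Li+].COc1cccc2cc(oc12)[B-]1(c3cc(OC)c(OC)c(OC)c3)OC(C)C(C)O1 | intermediate (not isolated)
8 | (2R,3R)-2-(trans-4,5-dimethyl-1,3,2-dioxaborolan-2-yl)-7-methoxy-3-methyl-2-(3,4,5-trimethoxyphenyl)-2,3-dihydro-1-benzofuran (aryl trans to the C3 methyl, boron cis to it) | c1cc(OC)c2c(c1)[C@@H](C)[C@](B1OC(C)C(C)O1)(c1cc(OC)c(OC)c(OC)c1)O2 | intermediate
9 | (2R,3R)-7-methoxy-3-methyl-2-(3,4,5-trimethoxyphenyl)-2,3-dihydro-1-benzofuran (trans) | c1cc(OC)c2c(c1)[C@@H](C)[C@H](c1cc(OC)c(OC)c(OC)c1)O2 | intermediate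
10 | (E)-1-bromoprop-1-ene | C/C=C/Br | starting material
11 | (2R,3R)-7-methoxy-3-methyl-5-(4,4,5,5-tetramethyl-1,3,2-dioxaborolan-2-yl)-2-(3,4,5-trimethoxyphenyl)-2,3-dihydro-1-benzofuran | CC1(C)OB(OC1(C)C)c1cc(OC)c2c(c1)[C@@H](C)[C@H](c1cc(OC)c(OC)c(OC)c1)O2 | intermediate (not isolated)
12 | (2R,3R)-7-methoxy-3-methyl-5-[(1E)-prop-1-en-1-yl]-2-(3,4,5-trimethoxyphenyl)-2,3-dihydro-1-benzofuran (trans) | C/C=C/c1cc(OC)c2c(c1)[C@@H](C)[C@H](c1cc(OC)c(OC)c(OC)c1)O2 | target

Total step count: 4 (steps 2 and 4 are one-pot operations).
Longest linear sequence: 4 steps (1 → 3 → 8 → 9 → 12).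

Steps most likely to fail

Step 2 (proposed new method). The borate may be methylated at a diolate oxygen or on ring C instead of at C3. The small methyl groups of the diolate may also discriminate the two faces of C3 only weakly, so that both anti adducts form. The fallback uses known chemistry only, sets out from boronic acid 1 and comes back at compound 9.
- Acylative Suzuki–Miyaura coupling of 1 with propanoic anhydride (Pd(OAc)2, PPh3, THF/H2O, 60 °C) gives 1-(3,4,5-trimethoxyphenyl)propan-1-one F1, which is also a catalogue compound.
- Palladium-catalysed ketone α-arylation with commercial 1-bromo-2-fluoro-3-methoxybenzene (Pd2(dba)3, Xantphos, NaOtBu, toluene, 80 °C) gives racemic 2-(2-fluoro-3-methoxyphenyl)-1-(3,4,5-trimethoxyphenyl)propan-1-one F2, whose α-stereocentre epimerises readily.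
- Noyori–Ikariya asymmetric transfer hydrogenation under dynamic kinetic resolution (RuCl[(R,R)-TsDPEN](p-cymene), HCO2H/Et3N, 40 °C) should give the Felkin-type syn alcohol (1R,2R)-2-(2-fluoro-3-methoxyphenyl)-1-(3,4,5-trimethoxyphenyl)propan-1-ol F3. The aryl/alkyl facial rule of the catalyst is expected to set C1, and the substrate then fixes C2.
- Intramolecular nucleophilic aromatic substitution of fluoride by the alkoxide (KOtBu, THF, 65 °C) closes the five-membered ring B. The carbinol C–O bond is not broken, so configuration is retained and the trans compound 9 results.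

Step 3. Protonolysis of the congested tertiary C–B bond may stall, or an invertive pathway may compete and erode the C2 configuration. The fallback sets out from 8 and comes back at 9. The C–B cleavage is pushed to completion with the stronger fluoride source TBAF·3H2O (toluene, 60 °C), accepting any loss of fidelity at C2. This gives 9 together with its C2 epimer (2S,3R)-7-methoxy-3-methyl-2-(3,4,5-trimethoxyphenyl)-2,3-dihydro-1-benzofuran F4. C2 is then corrected under thermodynamic control (CF3CO2H, CH2Cl2, 0 °C → rt). Reversible ionisation of the benzylic C2–O bond, with the cation stabilised by the para-methoxy group of ring C, and re-closure by the phenol should converge on the more stable trans isomer 9. C3, set in step 2, is not part of this equilibrium; mild acid and low temperature are chosen so that the cation does not lose the C3 proton.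

Step 4. A minor share of borylation at C6, next to the methoxy group, would pass through the one-pot sequence unnoticed. The coupling may also suffer from loss of the volatile alkenyl bromide, protodeboronation of the electron-rich aryl boronate or erosion of the E geometry. The fallback sets out from 11, now isolated and freed of any regioisomer after a separate borylation of 9, and comes back at 12 with the polarity of the coupling reversed.
- Oxidation of 11 (H2O2, NaOH, THF/H2O, 0 °C) gives the phenol (2R,3R)-7-methoxy-3-methyl-2-(3,4,5-trimethoxyphenyl)-2,3-dihydro-1-benzofuran-5-ol F5.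
- Triflation (PhNTf2, Et3N, CH2Cl2) gives (2R,3R)-7-methoxy-3-methyl-2-(3,4,5-trimethoxyphenyl)-2,3-dihydro-1-benzofuran-5-yl trifluoromethanesulfonate F6.
- Suzuki–Miyaura coupling of F6 with commercial potassium (E)-prop-1-enyltrifluoroborate (Pd(dppf)Cl2, Cs2CO3, THF/H2O, 70 °C), a non-volatile partner of defined geometry, gives 12.

Further compounds
F1 | step 2 | 1-(3,4,5-trimethoxyphenyl)propan-1-one | CCC(=O)c1cc(OC)c(OC)c(OC)c1
F2 | step 2 | 2-(2-fluoro-3-methoxyphenyl)-1-(3,4,5-trimethoxyphenyl)propan-1-one (racemic) | CC(C(=O)c1cc(OC)c(OC)c(OC)c1)c1cccc(OC)c1F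
F3 | step 2 | (1R,2R)-2-(2-fluoro-3-methoxyphenyl)-1-(3,4,5-trimethoxyphenyl)propan-1-ol | COc1cccc(c1F)[C@@H](C)[C@H](c1cc(OC)c(OC)c(OC)c1)O
F4 | step 3 | (2S,3R)-7-methoxy-3-methyl-2-(3,4,5-trimethoxyphenyl)-2,3-dihydro-1-benzofuran (cis, C2 epimer of 9) | c1cc(OC)c2c(c1)[C@@H](C)[C@@H](c1cc(OC)c(OC)c(OC)c1)O2
F5 | step 4 | (2R,3R)-7-methoxy-3-methyl-2-(3,4,5-trimethoxyphenyl)-2,3-dihydro-1-benzofuran-5-ol | Oc1cc(OC)c2c(c1)[C@@H](C)[C@H](c1cc(OC)c(OC)c(OC)c1)O2
F6 | step 4 | (2R,3R)-7-methoxy-3-methyl-2-(3,4,5-trimethoxyphenyl)-2,3-dihydro-1-benzofuran-5-yl trifluoromethanesulfonate | FC(F)(F)S(=O)(=O)Oc1cc(OC)c2c(c1)[C@@H](C)[C@H](c1cc(OC)c(OC)c(OC)c1)O2
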